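The data are simulated for an exercise; noise was put on by code.

**The question.** Which remedy gets more of the product D out of this flask, where enzyme Q works on solid substrate G with a further species X present, now that D stands still?

- alpha: G 20 mM; X 6 mM; Q 0.045 mol%; the very flask that is asked about, followed so far
- flask: G 20 mM; X 6.00 mM; Q 0.045 mol%; time 40 h

alpha run (percent of the G charged)

| time / h | D / % |
|---|---|
| 4.00 | 9.3 |
| 8.00 | 18.8 |
| 12.0 | 27.8 |
| 15.0 | 31.4 |
| 20.0 | 33.0 |
| 25.0 | 33.0 |

(scatter of a reading: 0.3 percentage points)

- given per volume of solution although it is solid: G
- what is taken out of D is counted as made
- the numbers in the tables scatter with a standard deviation of 0.3 percentage points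
- at the start none of G is in solution
- additions bring no volume worth counting

- autumn: at 40 h add Q, 50.0% of the amount charged, then wait 40 h
- winter: at 40 h take out 90% of the D then present, then wait 40 h
- dawn: change nothing and wait 40 h more

- D, in percent of the G first charged, at 40 h
- the remedy with the largest gain of D, or "none" below 2 percentage points (autumn / winter / dawn / none)
- D present, with what was taken out counted in, in percent of the G first charged, after winter
- D present, with what was taken out counted in, in percent of the G first charged, after dawn

**Two extremes.** In this flask D stopped at 33.0%, with 67.0% of the G not turned into D, so something other than the end of G stopped it. At one extreme the stop is an equilibrium: more Q adds nothing, and taking D out restarts the run. At the other, Q is lost as it works: more Q restarts the run, and taking D out adds nothing. Waiting adds nothing at either end.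

**Between them.** An approach to equilibrium slows as the distance shrinks. Yet D gained 9.3%, then 9.5 percentage points, then 9 points in equal steps of time, reaching 84.2% of the plateau reading at that pace. I therefore put this flask near the second extreme, with Q lost as it works.

**Carried quantity.** From the plateau reading, N = 733 moles of D per mole of Q charged, the turnover capacity (total turnover number). Adding 50.0% of the Q should buy 16 points, which is less than the unconverted G. At the early pace that takes 7.02 h, shorter than the 40 h allowed. So I commit to autumn, with winter and dawn staying at 33.0%.

**The forecast.** It differs from my reckoning, reading the plateau as an equilibrium: now 33%, best winter, g2 55%, g3 33%. Its ground against the other reading: “Enzyme death would bend the curve gradually, not stop it abruptly.”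

**The result.** This flask gives 33.1% now, and the best remedy is autumn. Autumn gains 17 points, winter 0 points and dawn 0 points, so g2 is 33.1% and g3 is 33.1%.

    L + Q ⇌ E (K = 88.0 M⁻¹, k = 991 M⁻¹ s⁻¹)
    E → Q + D (k = 1.15 s⁻¹)
    X + E → Z (k = 0.261 M⁻¹ s⁻¹)
    G ⇌ L, rate k4*(cs4 - [L]) while solid is left; crystals form when [L] > cs4 (solubility = 10.0 mM, k = 1.50 × 10⁻⁵ s⁻¹)

**What ran.** In this flask the steps L + Q to E and E to Q + D (L dissolved G, E the enzyme form holding it) each had 99.9% of their turnover up to 40.0 h done by 20.0 h, when Q stood at 0.0517% and the lost form Z at 99.9% of the catalyst charged. G went on dissolving after that, from 51.0% to 28.5% solid, and dissolved L rose to 38.4% by 40.0 h, while D stayed at 33.1%. Taking N as inverse in X, as X + E to Z has it, a neighbour flask with the same charges but 10 mM of X gets 440, hence 19.8% of D; that neighbour stood at 19.8%.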